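**Plan**

1. Retrosynthesis: C12=C13 is cut by cross-metathesis (allyl-decalin plus (S)-tulipalin B acetate); C8=C17 and C9–C11 go back to a C9 ketone; the C3–C4 bond of ring A is cut by a retro-1,2-shift that places C19 between C3 and C4, giving a ring-A-homo cis-2,3-epoxy silyl ether; that seven-membered ring is cut at C19=C4 (metathesis), C3–C19 (vinyl addition), C10–C1 and C5–C4 (conjugate addition–allylation).
2. Forward: ring B is the starting cyclohexenone; a seven-membered ring is closed by metathesis and contracted to ring A (key step); ring B is then adorned (C9 allyl, C8 methylene); the lactone is joined last.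
3. Enabling feature: O–C3–C4(CH3)(C19–O) is an aldol pattern whose alpha-carbon C4 is quaternary and lies in six-membered ring A (C1, C2, C3, C4, C5, C10). A beta-oxygenated aldehyde with a quaternary alpha-carbon is what the 1,2-shift of an epoxide delivers, so ring A can be drawn from the seven-membered ring C1, C2, C3, C19, C4, C5, C10.
4. Stereochemistry: C5 and C10 from ligand-controlled conjugate addition and anti allylation; C3 from reagent-controlled vinylation; C4 relayed from C3 by hydroxyl-directed epoxidation and anti migration; C9 by protonation next to the C8 ketone; C14 from (S)-3-hydroxy-gamma-butyrolactone; the E-olefin from metathesis.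

Key step: step 7

Remark: ent-labdane numbering (C1 to C20; C18 is the C4 methyl, C19 the oxygenated carbon on C4) is used for all intermediates; 2-methylcyclohex-2-en-1-one and (S)-3-hydroxy-gamma-butyrolactone are taken as commercial.

**Route**

Step 1
Reactants: 1 2-methylcyclohex-2-en-1-one
Product: 3 (2R,3R)-2-methyl-3-(prop-1-en-2-yl)-2-(prop-2-en-1-yl)cyclohexan-1-one, via bromomagnesium enolate 2 (not isolated)
Conditions: isopropenylmagnesium bromide, Cu(OTf)2 (3 mol%), chiral imidazolinium NHC precursor (4 mol%, enantiomer chosen for 3R), Et2O, −30 °C; then allyl iodide, DMPU, −30 °C → rt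
Reagents that add atoms: isopropenylmagnesium bromide CC(=C)[Mg]Br; allyl iodide C=CCI
Why: Copper–NHC-catalysed asymmetric conjugate addition of a Grignard reagent to a 2-substituted cyclohexenone should set C5 under ligand control, and the magnesium enolate 2 is then allylated at C10 anti to the new isopropenyl group (conjugate addition–enolate alkylation), so the C10 methyl ends cis and the allyl chain trans to the isopropenyl group.

Step 2
Reactants: 3 (2R,3R)-2-methyl-3-(prop-1-en-2-yl)-2-(prop-2-en-1-yl)cyclohexan-1-one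
Product: 4 3-[(1R,6R)-1-methyl-2-oxo-6-(prop-1-en-2-yl)cyclohexyl]propanal
Conditions: PdCl2(PhCN)2 (10 mol%), CuCl2·2H2O (10 mol%), AgNO2 (5 mol%), O2 (1 atm), t-BuOH/MeNO2 15:1, rt
Reagents that add atoms: dioxygen O=O
Why: The nitrite-modified Tsuji–Wacker oxidation should deliver oxygen to the terminal carbon of the unbiased monosubstituted olefin (aldehyde-selective), while the 1,1-disubstituted isopropenyl group and the ketone are inert to the divalent palladium catalyst; no stereocentre is formed.

Step 3
Reactants: 4 3-[(1R,6R)-1-methyl-2-oxo-6-(prop-1-en-2-yl)cyclohexyl]propanal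
Product: 5 (2R,3R)-2-[(3R)-3-hydroxypent-4-en-1-yl]-2-methyl-3-(prop-1-en-2-yl)cyclohexan-1-one
Conditions: divinylzinc (1.5 equiv), (−)-3-exo-(dimethylamino)isoborneol (10 mol%), toluene/Et2O, 0 °C; aq NH4Cl
Reagents that add atoms: divinylzinc C=C[Zn]C=C
Why: In this amino-alcohol-catalysed alkenylzinc addition to an aldehyde, the chiral zinc aminoalkoxide should deliver the vinyl group to the Si face and set C3 as (R) under reagent control, and the hindered ketone does not react with organozinc reagents.

Step 4
Reactants: 5 (2R,3R)-2-[(3R)-3-hydroxypent-4-en-1-yl]-2-methyl-3-(prop-1-en-2-yl)cyclohexan-1-one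
Product: 6 (1R,4R,7R)-4-hydroxy-2,7-dimethylbicyclo[5.4.0]undec-2-en-8-one
Conditions: second-generation Grubbs catalyst (5 mol%), CH2Cl2 (5 mM), 40 °C
Reagents that add atoms: none
Why: Ring-closing metathesis of the vinyl carbinol with the isopropenyl group should close the seven-membered ring as its trisubstituted olefin C19=C4 with loss of ethene; the two chains are trans-diequatorial on ring B, which allows the trans-fused bicycle, and no stereocentre is touched.

Step 5
Reactants: 6 (1R,4R,7R)-4-hydroxy-2,7-dimethylbicyclo[5.4.0]undec-2-en-8-one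
Product: 7 (1S,2S,3R,4R,7R)-2,3-epoxy-4-hydroxy-2,7-dimethylbicyclo[5.4.0]undecan-8-one
Conditions: VO(acac)2 (2 mol%), t-BuOOH (1.5 equiv), CH2Cl2, 0 °C → rt
Reagents that add atoms: tert-butyl hydroperoxide CC(C)(C)OO
Why: In this hydroxyl-directed epoxidation, the pentavalent vanadium alkylperoxide bound to the C3 alkoxide should deliver oxygen to the olefin face syn to the hydroxyl group (rule for cyclic allylic alcohols), fixing C19 and C4 of the cis-epoxy alcohol relative to C3.

Step 6
Reactants: 7 (1S,2S,3R,4R,7R)-2,3-epoxy-4-hydroxy-2,7-dimethylbicyclo[5.4.0]undecan-8-one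
Product: 8 (1S,2S,3R,4R,7R)-2,3-epoxy-2,7-dimethyl-4-(triethylsilyloxy)bicyclo[5.4.0]undecan-8-one
Conditions: Et3SiCl, imidazole, DMAP (cat.), DMF, 0 °C → rt
Reagents that add atoms: chlorotriethylsilane CC[Si](Cl)(CC)CC
Why: Silylation of the secondary alcohol turns it into the non-chelating silyloxy group that activates C3 as the migrating carbon; the ketone is not enolised under imidazole conditions.

Step 7
Reactants: 8 (1S,2S,3R,4R,7R)-2,3-epoxy-2,7-dimethyl-4-(triethylsilyloxy)bicyclo[5.4.0]undecan-8-one
Product: 9 (1S,2R,4aR,8aR)-1,4a-dimethyl-5-oxo-2-(triethylsilyloxy)decahydronaphthalene-1-carbaldehyde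
Conditions: MABR [MeAl(OAr)2, Ar = 4-bromo-2,6-di-tert-butylphenyl] (2.2 equiv), CH2Cl2, −78 → −40 °C; aq HCl
Reagents that add atoms: none
Why: The bulky oxophilic aluminium Lewis acid binds the epoxide oxygen, the C4–O bond lengthens, and the C3–C19 bond shifts from C19 to C4 on the face opposite the departing oxygen while C19 becomes the aldehyde carbon; this is the 1,2-shift (semipinacol rearrangement) of a 2,3-epoxy silyl ether to a beta-silyloxy aldehyde in its ring-contracting form, closely related to the Meinwald rearrangement of cycloalkene oxides. Ring A (C1, C2, C3, C4, C5, C10) is thus closed not by cyclisation of an open chain but by contraction of the seven-membered ring (C1, C2, C3, C19, C4, C5, C10), with C19 extruded as the exocyclic formyl group. The only new stereocentre, quaternary C4, is set by the epoxide configuration with inversion (methyl equatorial, formyl axial and cis to the C10 methyl), and C3 migrates with retention so that its silyloxy group ends equatorial and cis to C19; both trace back to the C3 carbinol through the directed epoxidation. The step needs C4–O rather than C19–O cleavage, which the tertiary centre and the inductively withdrawing silyloxy-bearing neighbour of C19 should secure, and it needs migration of C3 rather than of the C19 hydrogen (which would give a ring-retained ketone), which the high migratory aptitude of a silyloxy-substituted carbon and the bulky aryloxide ligands should secure. The C9 ketone only consumes one equivalent of Lewis acid, and the product can neither epimerise nor eliminate because C4 carries no hydrogen.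

Step 8
Reactants: 9 (1S,2R,4aR,8aR)-1,4a-dimethyl-5-oxo-2-(triethylsilyloxy)decahydronaphthalene-1-carbaldehyde
Product: 10 (4aR,5R,6R,8aR)-5-(hydroxymethyl)-5,8a-dimethyl-6-(triethylsilyloxy)octahydronaphthalen-1(2H)-one
Conditions: NaBH4, MeOH/CH2Cl2, −78 → −40 °C
Reagents that add atoms: none
Why: Borohydride reduction at low temperature should be chemoselective for the aldehyde over the ketone flanked by quaternary C10, and no stereocentre is affected.

Step 9
Reactants: 10 (4aR,5R,6R,8aR)-5-(hydroxymethyl)-5,8a-dimethyl-6-(triethylsilyloxy)octahydronaphthalen-1(2H)-one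
Product: 12 3,19-O-isopropylidene acetonide of the C9 ketone [(3R,4R,5R,10R), 2,2-dimethyl-1,3-dioxane across O3 and O19], via diol 11 (not isolated)
Conditions: TsOH·H2O (cat.), MeOH, rt; then 2,2-dimethoxypropane, acetone, rt
Reagents that add atoms: 2,2-dimethoxypropane COC(C)(C)OC
Why: Acid-catalysed methanolysis should remove the triethylsilyl ether to give diol 11, and transacetalisation then closes the six-membered 1,3-dioxane across the cis-disposed equatorial C3 hydroxyl and axial C19 hydroxymethyl groups.

Step 10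
Reactants: 12 3,19-O-isopropylidene acetonide of the C9 ketone
Product: 13 C9-methylidene acetonide [(3R,4R,5S,10R), exocyclic C9=C11]
Conditions: Ph3PCH3Br, KOtBu, toluene, 90 °C
Reagents that add atoms: methyltriphenylphosphonium bromide C[P+](c1ccccc1)(c1ccccc1)c1ccccc1.[Br-]
Why: Wittig methylenation with the small non-stabilised ylide should convert the hindered C9 ketone into the exocyclic olefin, and the acetonide is stable to base.

Step 11
Reactants: 13 C9-methylidene acetonide
Product: 14 C8-hydroxy C9-methylidene acetonide (mixture of C8 epimers)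
Conditions: SeO2 (0.5 equiv), t-BuOOH, CH2Cl2, rt
Reagents that add atoms: selenium dioxide O=[Se]=O (oxygen carrier); tert-butyl hydroperoxide CC(C)(C)OO
Why: Selenium dioxide allylic oxidation (ene reaction then 2,3-sigmatropic shift) should hydroxylate the only allylic methylene, C8 (C10 is quaternary), and return the double bond to C9=C11; the C8 configuration is inconsequential because it is oxidised next.

Step 12
Reactants: 14 C8-hydroxy C9-methylidene acetonide
Product: 15 C8-oxo C9-methylidene acetonide [(3R,4R,5S,10R), exocyclic enone]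
Conditions: Dess–Martin periodinane, NaHCO3, CH2Cl2, 0 °C → rt
Reagents that add atoms: none
Why: Dess–Martin oxidation of the secondary allylic alcohol should give the exocyclic enone, in which the carbonyl now sits at C8 and the acceptor carbon is C11.

Step 13
Reactants: 15 C8-oxo C9-methylidene acetonide
Product: 17 C8-oxo C9-allyl acetonide [(3R,4R,5S,9S,10R), allyl equatorial], via bromomagnesium enolate 16 (not isolated)
Conditions: CH2=CHMgBr, CuBr·SMe2 (10 mol%), THF, −78 → −40 °C; aq NH4Cl
Reagents that add atoms: vinylmagnesium bromide C=C[Mg]Br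
Why: Copper-catalysed conjugate addition of the vinyl Grignard reagent to the unhindered exocyclic carbon C11 should give enolate 16, and protonation anti to the axial C10 methyl (also the thermodynamic outcome for this epimerisable centre next to the C8 ketone) places the new allyl chain equatorial at C9.

Step 14
Reactants: 17 C8-oxo C9-allyl acetonide
Product: 18 3,19-O-isopropylidene-14,15,16-trinor-ent-labda-8(17),12-diene-3,19-diol [(3R,4R,5S,9R,10S)]
Conditions: Ph3PCH3Br, KOtBu, THF, 0 °C → rt
Reagents that add atoms: methyltriphenylphosphonium bromide C[P+](c1ccccc1)(c1ccccc1)c1ccccc1.[Br-]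
Why: Wittig methylenation of the C8 ketone should install the exocyclic C8=C17 methylene, and any epimerisation at C9 by the basic ylide converges on the more stable equatorial side chain.

Step 15
Reactants: 19 (4S)-4-hydroxyoxolan-2-one [(S)-3-hydroxy-gamma-butyrolactone]
Product: 21 (3S,4S)-3-[(dimethylamino)methyl]-4-hydroxyoxolan-2-one, via dilithium dianion 20 (not isolated)
Conditions: LiN(iPr)2 (2.2 equiv), THF, −78 → −40 °C; then Eschenmoser's salt, −78 °C → rt; aq NH4Cl
Reagents that add atoms: dimethyl(methylidene)ammonium iodide C[N+](C)=C.[I-]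
Why: The alkoxide–enolate dianion of a beta-hydroxy lactone should be aminomethylated at C13 anti to the alkoxide (Mannich reaction); the alkoxide is a poor leaving group, so beta-elimination does not compete and C14 is untouched.

Step 16
Reactants: 21 (3S,4S)-3-[(dimethylamino)methyl]-4-hydroxyoxolan-2-one
Product: 23 (4S)-4-hydroxy-3-methylideneoxolan-2-one [(S)-tulipalin B], via ammonium iodide 22 (not isolated)
Conditions: MeI, MeOH, rt; then aq NaHCO3, CH2Cl2, rt
Reagents that add atoms: none
Why: N-Methylation should give ammonium salt 22, and mild base then effects E1cB (Hofmann-type) loss of trimethylamine, a far better leaving group than the ring hydroxyl, to give the alpha-methylene lactone.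

Step 17
Reactants: 23 (4S)-4-hydroxy-3-methylideneoxolan-2-one
Product: 24 (3S)-4-methylidene-5-oxooxolan-3-yl acetate
Conditions: Ac2O, pyridine, DMAP (cat.), CH2Cl2, 0 °C
Reagents that add atoms: acetic anhydride CC(=O)OC(C)=O
Why: Standard O-acetylation of the secondary alcohol places the C14 acetate before fragment coupling, so no late differentiation of three hydroxyl groups is needed.

Step 18
Reactants: 18 3,19-O-isopropylidene-14,15,16-trinor-ent-labda-8(17),12-diene-3,19-diol; 24 (3S)-4-methylidene-5-oxooxolan-3-yl acetate (3 equiv)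
Product: 25 14-O-acetyl-3,19-O-isopropylideneandrographolide
Conditions: second-generation Hoveyda–Grubbs catalyst (5–10 mol%), 2,6-dichloro-1,4-benzoquinone (10 mol%), CH2Cl2, 40 °C
Reagents that add atoms: none
Why: Cross-metathesis of the terminal monosubstituted olefin with the alpha-methylene gamma-butyrolactone (acrylate-type partner in excess) should give the trisubstituted alkylidene lactone with the chain trans to the carbonyl (E, favoured in the reversible metathesis), while the hindered 1,1-disubstituted C8=C17 methylene does not engage.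

Step 19
Reactants: 25 14-O-acetyl-3,19-O-isopropylideneandrographolide
Product: 26 14-O-acetylandrographolide (target)
Conditions: AcOH/H2O 7:3, rt
Reagents that add atoms: none
Why: Mild aqueous acetic acid should hydrolyse the 1,3-dioxane acetonide without cleaving the allylic acetate or isomerising the exocyclic olefin.

**Compound list**

1 | 2-methylcyclohex-2-en-1-one | CC1=CCCCC1=O | starting material
2 | bromomagnesium (3R)-2-methyl-3-(prop-1-en-2-yl)cyclohex-1-en-1-olate | C=C(C)[C@H]1CCCC(O[Mg]Br)=C1C | intermediate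
3 | (2R,3R)-2-methyl-3-(prop-1-en-2-yl)-2-(prop-2-en-1-yl)cyclohexan-1-one | C=CC[C@]1(C)[C@@H](C(C)=C)CCCC1=O | intermediate
4 | 3-[(1R,6R)-1-methyl-2-oxo-6-(prop-1-en-2-yl)cyclohexyl]propanal | O=CCC[C@]1(C)[C@@H](C(C)=C)CCCC1=O | intermediate
5 | (2R,3R)-2-[(3R)-3-hydroxypent-4-en-1-yl]-2-methyl-3-(prop-1-en-2-yl)cyclohexan-1-one | C=C[C@H](O)CC[C@]1(C)[C@@H](C(C)=C)CCCC1=O | intermediate
6 | (1R,4R,7R)-4-hydroxy-2,7-dimethylbicyclo[5.4.0]undec-2-en-8-one (ring-A-homo allylic alcohol, trans-fused, OH cis to the angular methyl) | O[C@H]1C=C(C)[C@H]2CCCC(=O)[C@]2(C)CC1 | intermediate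
7 | (1S,2S,3R,4R,7R)-2,3-epoxy-4-hydroxy-2,7-dimethylbicyclo[5.4.0]undecan-8-one (cis-epoxy alcohol) | O[C@H]1[C@H]2O[C@@]2(C)[C@H]3CCCC(=O)[C@]3(C)CC1 | intermediate
8 | (1S,2S,3R,4R,7R)-2,3-epoxy-2,7-dimethyl-4-(triethylsilyloxy)bicyclo[5.4.0]undecan-8-one | CC[Si](CC)(CC)O[C@H]1[C@H]2O[C@@]2(C)[C@H]3CCCC(=O)[C@]3(C)CC1 | intermediate
9 | (1S,2R,4aR,8aR)-1,4a-dimethyl-5-oxo-2-(triethylsilyloxy)decahydronaphthalene-1-carbaldehyde | CC[Si](CC)(CC)O[C@@H]1CC[C@@]2(C)C(=O)CCC[C@@H]2[C@]1(C)C=O | intermediate
10 | (4aR,5R,6R,8aR)-5-(hydroxymethyl)-5,8a-dimethyl-6-(triethylsilyloxy)octahydronaphthalen-1(2H)-one | CC[Si](CC)(CC)O[C@@H]1CC[C@@]2(C)C(=O)CCC[C@@H]2[C@]1(C)CO | intermediate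
11 | (4aR,5R,6R,8aR)-6-hydroxy-5-(hydroxymethyl)-5,8a-dimethyloctahydronaphthalen-1(2H)-one | O[C@@H]1CC[C@@]2(C)C(=O)CCC[C@@H]2[C@]1(C)CO | intermediate
12 | 3,19-O-isopropylidene acetonide of 11, C9 ketone, (3R,4R,5R,10R) | CC1(C)OC[C@@]2(C)[C@H]3CCCC(=O)[C@]3(C)CC[C@H]2O1 | intermediate
13 | C9-methylidene acetonide, (3R,4R,5S,10R) | CC1(C)OC[C@@]2(C)[C@H]3CCCC(=C)[C@]3(C)CC[C@H]2O1 | intermediate
14 | C8-hydroxy C9-methylidene acetonide (C8 epimers) | CC1(C)OC[C@@]2(C)[C@H]3CCC(O)C(=C)[C@]3(C)CC[C@H]2O1 | intermediate
15 | C8-oxo C9-methylidene acetonide, (3R,4R,5S,10R) | CC1(C)OC[C@@]2(C)[C@H]3CCC(=O)C(=C)[C@]3(C)CC[C@H]2O1 | intermediate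
16 | bromomagnesium C8 enolate of 17 | CC1(C)OC[C@@]2(C)[C@H]3CCC(O[Mg]Br)=C(CC=C)[C@]3(C)CC[C@H]2O1 | intermediate
17 | C8-oxo C9-allyl acetonide, (3R,4R,5S,9S,10R) | CC1(C)OC[C@@]2(C)[C@H]3CCC(=O)[C@@H](CC=C)[C@]3(C)CC[C@H]2O1 | intermediate
18 | 3,19-O-isopropylidene-14,15,16-trinor-ent-labda-8(17),12-diene-3,19-diol, (3R,4R,5S,9R,10S) | CC1(C)OC[C@@]2(C)[C@H]3CCC(=C)[C@@H](CC=C)[C@]3(C)CC[C@H]2O1 | intermediate
19 | (4S)-4-hydroxyoxolan-2-one | O=C1C[C@H](O)CO1 | starting material
20 | dilithium alkoxide–enolate of 19 | [Li]O[C@@H]1COC(O[Li])=C1 | intermediate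
21 | (3S,4S)-3-[(dimethylamino)methyl]-4-hydroxyoxolan-2-one | CN(C)C[C@@H]1C(=O)OC[C@H]1O | intermediate
22 | [(3S,4S)-4-hydroxy-2-oxooxolan-3-yl]methyl(trimethyl)ammonium iodide | C[N+](C)(C)C[C@@H]1C(=O)OC[C@H]1O.[I-] | intermediate
23 | (4S)-4-hydroxy-3-methylideneoxolan-2-one | C=C1C(=O)OC[C@H]1O | intermediate
24 | (3S)-4-methylidene-5-oxooxolan-3-yl acetate | C=C1C(=O)OC[C@H]1OC(C)=O | intermediate
25 | 14-O-acetyl-3,19-O-isopropylideneandrographolide | CC1(C)OC[C@@]2(C)[C@H]3CCC(=C)[C@@H](C/C=C4/C(=O)OC[C@H]4OC(C)=O)[C@]3(C)CC[C@H]2O1 | intermediate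
26 | 14-O-acetylandrographolide | C=C1CC[C@@H]2[C@](C)(CO)[C@H](O)CC[C@@]2(C)[C@@H]1C/C=C1/C(=O)OC[C@H]1OC(C)=O | target

**Count and risks**

Total step count: 19. Longest linear sequence: 16 steps (steps 1–14, 18 and 19); steps 15–17 make the lactone fragment.

Step 7 (ring contraction). What may go wrong: after C4–O cleavage the C19 hydrogen may migrate instead of C3 (ring-retained ketone), the cation may be lost by elimination, or the C9 carbonyl oxygen may capture it. Fallback, setting out from 7 and coming back at 12: Dess–Martin oxidation of 7 gives the cis-epoxy diketone F4. BF3·OEt2 in CH2Cl2 then brings about the classical rearrangement of an alpha,beta-epoxy ketone, in which the C3 acyl group (a better migrating group than hydrogen) shifts from C19 to C4 with inversion and ring contraction, giving the 2-formyl ketone F5 with the same C4 configuration. NaBH4 reduces the aldehyde and both ketones to the triol F6 (equatorial C3 alcohol by axial hydride delivery). 2,2-Dimethoxypropane/PPTS closes the 3,19-acetonide to give the C9 alcohol F7, and Dess–Martin oxidation of that alcohol returns 12.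

Step 1 (asymmetric conjugate addition–allylation). What may go wrong: poor facial selectivity with an alkenyl Grignard reagent, or sluggish allylation of the hindered magnesium enolate. Fallback, setting out from 1 and coming back at 5: achiral CuBr·SMe2-catalysed conjugate addition of isopropenylmagnesium bromide and allylation with allyl bromide/HMPA gives the trans ketone as a racemate, that is 3 together with the enantiomeric ketone F1. Step 2 converts the pair into 4 and the enantiomeric keto aldehyde F2. The reagent-controlled vinylation of step 3 then gives 5 and the diastereomeric allylic alcohol F3 (same (R)-carbinol, mirror-image ring), which are separated by chromatography, so the absolute configuration of the series rests on the vinylation alone.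

Step 18 (cross-metathesis). What may go wrong: slow or unselective metathesis of the hindered 1,1-disubstituted olefin of 24, homodimerisation of 18, E/Z mixtures, or isomerisation of 24 to the butenolide. Fallback (aldol–elimination instead of metathesis), setting out from 15 and coming back at 25: conjugate addition of 2-lithio-1,3-dithiane (from 1,3-dithiane and n-BuLi, THF/HMPA) to 15 gives the keto dithiane F8. Wittig methylenation gives the dithiane olefin F9, and MeI/CaCO3 in aqueous MeCN unmasks the C12 aldehyde F10. Aldol addition of the lithium enolate (LiN(iPr)2, −78 °C) of (4S)-4-(tert-butyldimethylsilyloxy)oxolan-2-one F11 (from 19, TBSCl, imidazole) gives the aldol adduct F12. Mesylation (MsCl, Et3N) gives the mesylate F13, and DBU-induced E1cB elimination gives the E-alkylidene silyl ether F14. HF·pyridine gives 3,19-O-isopropylideneandrographolide F15, and acetylation (Ac2O, pyridine) returns 25.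

Further compounds
F1 | step 1 | (2S,3S)-2-methyl-3-(prop-1-en-2-yl)-2-(prop-2-en-1-yl)cyclohexan-1-one | C=CC[C@@]1(C)[C@H](C(C)=C)CCCC1=O
F2 | step 1 | 3-[(1S,6S)-1-methyl-2-oxo-6-(prop-1-en-2-yl)cyclohexyl]propanal | O=CCC[C@@]1(C)[C@H](C(C)=C)CCCC1=O
F3 | step 1 | (2S,3S)-2-[(3R)-3-hydroxypent-4-en-1-yl]-2-methyl-3-(prop-1-en-2-yl)cyclohexan-1-one | C=C[C@H](O)CC[C@@]1(C)[C@H](C(C)=C)CCCC1=O
F4 | step 7 | cis-2,3-epoxy-2,7-dimethylbicyclo[5.4.0]undecane-4,8-dione (epoxy diketone from 7) | O=C1[C@H]2O[C@@]2(C)[C@H]3CCCC(=O)[C@]3(C)CC1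
F5 | step 7 | 1,4a-dimethyl-2,5-dioxodecahydronaphthalene-1-carbaldehyde (formyl axial) | O=C1CC[C@@]2(C)C(=O)CCC[C@@H]2[C@]1(C)C=O
F6 | step 7 | 5-(hydroxymethyl)-5,8a-dimethyldecahydronaphthalene-1,6-diol (C9 epimers, equatorial C3 alcohol) | O[C@@H]1CC[C@@]2(C)C(O)CCC[C@@H]2[C@]1(C)CO
F7 | step 7 | 3,19-O-isopropylidene acetonide with C9 alcohol (C9 epimers) | CC1(C)OC[C@@]2(C)[C@H]3CCCC(O)[C@]3(C)CC[C@H]2O1
F8 | step 18 | C8-oxo C9-(1,3-dithian-2-ylmethyl) acetonide | CC1(C)OC[C@@]2(C)[C@H]3CCC(=O)[C@@H](CC4SCCCS4)[C@]3(C)CC[C@H]2O1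
F9 | step 18 | C8-methylidene C9-(1,3-dithian-2-ylmethyl) acetonide | CC1(C)OC[C@@]2(C)[C@H]3CCC(=C)[C@@H](CC4SCCCS4)[C@]3(C)CC[C@H]2O1
F10 | step 18 | 3,19-O-isopropylidene-13,14,15,16-tetranor-ent-labd-8(17)-en-12-al | CC1(C)OC[C@@]2(C)[C@H]3CCC(=C)[C@@H](CC=O)[C@]3(C)CC[C@H]2O1
F11 | step 18 | (4S)-4-(tert-butyldimethylsilyloxy)oxolan-2-one | O=C1C[C@H](O[Si](C)(C)C(C)(C)C)CO1
F12 | step 18 | aldol adduct of F10 and F11 (C12 carbinol epimers, C13 trans to the silyloxy group) | CC1(C)OC[C@@]2(C)[C@H]3CCC(=C)[C@@H](CC(O)[C@@H]4C(=O)OC[C@H]4O[Si](C)(C)C(C)(C)C)[C@]3(C)CC[C@H]2O1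
F13 | step 18 | C12 methanesulfonate of F12 | CC1(C)OC[C@@]2(C)[C@H]3CCC(=C)[C@@H](CC(OS(C)(=O)=O)[C@@H]4C(=O)OC[C@H]4O[Si](C)(C)C(C)(C)C)[C@]3(C)CC[C@H]2O1
F14 | step 18 | 14-O-(tert-butyldimethylsilyl)-3,19-O-isopropylideneandrographolide | CC1(C)OC[C@@]2(C)[C@H]3CCC(=C)[C@@H](C/C=C4/C(=O)OC[C@H]4O[Si](C)(C)C(C)(C)C)[C@]3(C)CC[C@H]2O1
F15 | step 18 | 3,19-O-isopropylideneandrographolide | CC1(C)OC[C@@]2(C)[C@H]3CCC(=C)[C@@H](C/C=C4/C(=O)OC[C@H]4O)[C@]3(C)CC[C@H]2O1
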